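All runs stem from a simulated flask with constants of no real substance, noise included.

If you hold a ruler to the two earlier runs and extend each slope to the end of the asked time, you get a quick bench estimate. You also soon find where it breaks.

| flask | starting material | partner | second reagent | temperature | remark | time |
|---|---|---|---|---|---|---|
| spring | 0.0070 M | 7 mM | 0.035 M | 45 °C | run made earlier |  |
| dusk | 0.028 M | 7 mM | 0.035 M | 78 °C | run made earlier |  |
| Sunday's | 0.014 M | 7.00 mM | 0.0350 M |  | at 30 °C until 20 h, from then on at 90 °C | 2.5 d |
| Monday's | 0.014 M | 7.00 mM | 0.0350 M | 30 °C |  | 2.5 d |
| Thursday's | 0.014 M | 7.00 mM | 0.0350 M | 90 °C |  | 2.5 d |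
| Saturday's | 0.014 M | 7.00 mM | 0.0350 M | 60 °C |  | 2.5 d |

| spring: time / h | spring: target / % | dusk: time / h | dusk: target / % |
|---|---|---|---|
| 3.00 | 0.9 | 0.500 | 2.7 |
| 5.00 | 0.2 | 1.00 | 1.8 |
| 8.00 | 1.3 | 1.33 | 4.3 |
| 12.0 | 2.8 | 2.50 | 7.1 |
| 20.0 | 5.8 | 4.00 | 10.2 |
| 30.0 | 8.0 | 6.00 | 10.8 |

(each reading ± 1 percentage point)



- which flask leads in amount of target, in percent of the starting material charged ("all alike" within 1.5 percentage points) (Sunday's / Monday's / Thursday's / Saturday's / all alike)
- how much target is there at the end, in percent of the starting material charged: Sunday's
- how much target is there at the end, in percent of the starting material charged: Monday's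
- how much target is there at the end, in percent of the starting material charged: Thursday's
- how much target is there at the end, in percent of the starting material charged: Saturday's

1. The rule of thumb is that a slope read off the readings goes on. The spring run, from its reading at 12.0 h to its reading at 30.0 h, carried through 2.5 d, gives 17.3%. That is a believable figure.

2. The dusk run, on its early slope from 1.00 h to 2.50 h, carried through the same time, gives 212% of the starting material charged. That is impossible, so the ruler stops here.

3. The border comes from a ratio of charges. Suppose each target carries one partner, and freeze the stoichiometric ceiling C, the partner charge over the starting material charge, in percent. For Sunday's, Monday's, Thursday's and Saturday's, C is 50.0%. For the dusk run it is 25.0%.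

4. The last dusk reading, 10.8%, lies below the dusk ceiling, at 43.2% of it. That share is a reading and carries the scatter. My own reckoning takes the same share of C for a warm flask that levels off, which gives 21.6% for Saturday's and for Thursday's.

5. The forecast picks Saturday's, with Sunday's at 10.5%, Monday's at 2%, Thursday's at 10% and Saturday's at 16%. One of its grounds reads: “Sunday's flask gains almost nothing from its cold period, so it should resemble Thursday's.” My figure for Saturday's is higher than the forecast's, and my figure for Thursday's is higher too.

6. The flasks give Sunday's 3.79%, Monday's 2.05%, Thursday's 1.69% and Saturday's 26.5%, so Saturday's leads.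

    starting material + partner → intermediate (k = 0.0130 L mol⁻¹ s⁻¹, Ea = 67.0 kJ mol⁻¹)
    second reagent + intermediate → target (k = 3.80 × 10⁻⁴ L mol⁻¹ s⁻¹, Ea = 91.0 kJ mol⁻¹)
    starting material + second reagent → side product (k = 0.00240 L mol⁻¹ s⁻¹, Ea = 53.0 kJ mol⁻¹)
    second reagent + target → over-reaction product (k = 7.10 × 10⁻⁵ L mol⁻¹ s⁻¹, Ea = 87.0 kJ mol⁻¹)
    (constants at 60 °C)

Thursday's ends far under C. The largest single effect there is second reagent turning target into over-reaction product. With that step taken away, Thursday's holds 44.2%, still below C. So C bounds what the partner can carry into target, and Thursday's loses target to over-reaction product while it stands.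

7. Take the neighbour of Saturday's charged with 0.028 M of partner. The partner charge now exceeds the starting material charge, so C is capped at 100%, twice the old value, and scaling Saturday's by that gives 53.0%. The computed flask holds 53.2%.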